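**Retrosynthetic overview**
1. The last bond made is the diaryl ether C-O bond. It is cut to a ring A phenol (methyl 2-hydroxy-4-methoxy-6-pentanoylbenzoate) and an unprotected ring B bromide (olivetolic acid brominated next to the pentyl group).
2. Ring B is bought intact as olivetolic acid. One bromination marks the carbon that will carry the oxygen.
3. The ring A ketone comes from butyl delivery to the only reactive ester of dimethyl 3-hydroxy-5-methoxyphthalate.
4. Ring A is the only ring built, by Diels-Alder reaction and aromatisation of a 1,1,3-trioxygenated diene with dimethyl but-2-ynedioate.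
5. Order: ring A is formed in step 2, ring B comes from the bottle, and the two are joined in the final step. No protecting groups are used.

Assumption: the SMILES holds no stereocentre, no stereogenic double bond and no configurationally stable axis, so the target is achiral and needs no enantiocontrol; olivetolic acid and methyl (E)-3-methoxybut-2-enoate are taken as catalogue chemicals.

**Step 1**
Reactants: 1 methyl (E)-3-methoxybut-2-enoate
Product: 2 1,3-dimethoxy-1-(trimethylsilyloxy)buta-1,3-diene (Brassard diene)
Conditions: LiN(iPr)2 (1.1 equiv, commercial solution), THF, −78 °C, 1 h; Me3SiCl (1.3 equiv), −78 °C to rt; pentane, filtration, bulb-to-bulb distillation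
Reagents that add atoms: chlorotrimethylsilane, C[Si](C)(C)Cl
Why: Kinetic γ-deprotonation of the vinylogous carbonate and O-silylation of the extended enolate (silyl ketene acetal formation) is the standard entry to this diene; no stereocentre is formed, and the ketene acetal geometry is lost on aromatisation.

**Step 2**
Reactants: 2 1,3-dimethoxy-1-(trimethylsilyloxy)buta-1,3-diene; 3 dimethyl but-2-ynedioate
Product: 5 dimethyl 3-hydroxy-5-methoxyphthalate, via Diels-Alder cycloadduct 4 (not isolated)
Conditions: toluene, 0 °C to rt, 16 h; then 1 M HCl, THF, rt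
Reagents that add atoms: none
Why: This is a normal-electron-demand Diels-Alder reaction of a very electron-rich diene with a symmetrical alkyne diester (so no regiochemical issue), after which acid hydrolysis of the mixed silyl ketal in racemic 4 expels Me3SiOH and MeOH and the dienone tautomerises to the phenol, erasing the only stereocentre.

**Step 3**
Reactants: 5 dimethyl 3-hydroxy-5-methoxyphthalate
Product: 7 methyl 2-hydroxy-4-methoxy-6-pentanoylbenzoate, via Weinreb amide 6 (not isolated)
Conditions: MeNH(OMe)·HCl (1.3 equiv), iPrMgCl (3.7 equiv), THF, −20 °C, 1 h; then n-BuMgCl (1.5 equiv), −20 to 0 °C; cold 1 M HCl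
Reagents that add atoms: n-butylmagnesium chloride, CCCC[Mg]Cl; N,O-dimethylhydroxylamine hydrochloride, CNOC.Cl (its N(OMe)Me group stands only in 6)
Why: The magnesium phenoxide formed first switches off the neighbouring ester (ortho O-, para OMe, flanked on both sides), so ClMgN(OMe)Me attacks only the other ester, and the chelated adduct of 6 with n-BuMgCl holds until the quench (one-pot ester to Weinreb amide to ketone, Weinreb ketone synthesis).

**Step 4**
Reactants: 8 olivetolic acid (2,4-dihydroxy-6-pentylbenzoic acid)
Product: 9 3-bromo-4,6-dihydroxy-2-pentylbenzoic acid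
Conditions: NBS (1.0 equiv), MeCN, −20 to 0 °C, dark
Reagents that add atoms: N-bromosuccinimide, O=C1CCC(=O)N1Br
Why: Electrophilic aromatic bromination goes to the ring CH next to the pentyl group (para to the chelated OH, ortho to the free OH) rather than between the two hydroxyls, as in the bromination of 2,4-dihydroxybenzoic acid to its 5-bromo acid and of olivetol to its 4,6-dibromide, and one equivalent at low temperature limits dibromide and bromodecarboxylation.

**Step 5**
Reactants: 7 methyl 2-hydroxy-4-methoxy-6-pentanoylbenzoate; 9 3-bromo-4,6-dihydroxy-2-pentylbenzoic acid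
Product: 10 4,6-dihydroxy-3-[5-methoxy-2-(methoxycarbonyl)-3-pentanoylphenoxy]-2-pentylbenzoic acid (target)
Conditions: 7 (2.5 equiv, excess recovered), Cs2CO3 (5 equiv), 4 Å molecular sieves, degassed DMF, Ar, 35 °C; 9 (1.0 equiv) and [Fe(C5H5)2]PF6 (10 mol %) in MeCN added together over 8 h by syringe pump; cold aq. citric acid
Reagents that add atoms: none
Why: Proposed new method: phenoxyl-radical-enabled SNAr cross-etherification of an unprotected bromoresorcylic acid; Cs2CO3 ionises 9 at CO2H and at the OH next to C-Br, [Fe(C5H5)2]PF6 takes one electron from this phenoxide (the most easily oxidised species present), and in the resulting phenoxyl radical the oxygen radical ortho to C-Br is a transient acceptor far stronger than nitro, so the caesium phenoxide of 7 (too electron-poor for the mediator to oxidise) adds to C-Br perpendicular to the ring plane, where the flanking pentyl and oxygen hinder much less than they hinder metal insertion, bromide leaves, and the product phenoxyl radical takes an electron from fresh phenoxide of 9 or from Fe(C5H5)2 to carry the chain; the process is redox-neutral, so the oxidation-prone 1,2,4-trioxygenated product never meets a stoichiometric oxidant, the excess of 7 and the slow feed of 9 suppress self-etherification of 9, 35 °C spares the base-sensitive keto ester, and a Smiles shift of the aryl group to the neighbouring oxygen is uphill because the phenoxide para to the carboxylate is the better stabilised one; closest known reaction types are the SNAr of 4-halophenols with carboxylates through transient phenoxyl radicals and the oxidant-initiated halide-displacement polymerisation of 4-bromo-2,6-dimethylphenoxide to poly(phenylene ether), neither of which is an established method for a discrete 1:1 cross-coupling of two different phenols or has been shown on a resorcylic acid.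

**Compound list**
1 | methyl (E)-3-methoxybut-2-enoate | CO/C(C)=C/C(=O)OC | starting material
2 | 1,3-dimethoxy-1-(trimethylsilyloxy)buta-1,3-diene (ketene acetal geometry undefined and without consequence) | C=C(OC)C=C(OC)O[Si](C)(C)C | intermediate
3 | dimethyl but-2-ynedioate | COC(=O)C#CC(=O)OC | starting material
4 | dimethyl 3,5-dimethoxy-3-(trimethylsilyloxy)cyclohexa-1,4-diene-1,2-dicarboxylate (racemic, not isolated) | COC(=O)C1=C(C(=O)OC)C(OC)(O[Si](C)(C)C)C=C(OC)C1 | intermediate
5 | dimethyl 3-hydroxy-5-methoxyphthalate | COC(=O)c1cc(OC)cc(O)c1C(=O)OC | intermediate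
6 | methyl 2-hydroxy-4-methoxy-6-[methoxy(methyl)carbamoyl]benzoate (not isolated) | CON(C)C(=O)c1cc(OC)cc(O)c1C(=O)OC | intermediate
7 | methyl 2-hydroxy-4-methoxy-6-pentanoylbenzoate | CCCCC(=O)c1cc(OC)cc(O)c1C(=O)OC | intermediate
8 | olivetolic acid (2,4-dihydroxy-6-pentylbenzoic acid) | CCCCCc1cc(O)cc(O)c1C(=O)O | starting material
9 | 3-bromo-4,6-dihydroxy-2-pentylbenzoic acid | CCCCCc1c(Br)c(O)cc(O)c1C(=O)O | intermediate
10 | 4,6-dihydroxy-3-[5-methoxy-2-(methoxycarbonyl)-3-pentanoylphenoxy]-2-pentylbenzoic acid (achiral) | CCCCCc1c(Oc2cc(OC)cc(C(=O)CCCC)c2C(=O)OC)c(O)cc(O)c1C(=O)O | target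

**Totals**
Total step count: 5. Longest linear sequence: 4 (steps 1, 2, 3, 5).

**Three steps most likely to fail**

Step 5 (the proposed new step). Three failure modes are likely:
- 9 may etherify itself to oligomers.
- The ring B radical may dimerise at its free ring CH.
- The chains may be too short.

The fallback is closed-shell copper catalysis on a fully protected bromide, which is known chemistry. It sets out from 9 (with 7) and comes back at 10.
- 9 is perbenzylated (BnBr, K2CO3, DMF, 50 °C) to benzyl 4,6-bis(benzyloxy)-3-bromo-2-pentylbenzoate F1.
- Ullmann ether coupling of F1 with 7 (CuI 20 mol %, picolinic acid 40 mol %, K3PO4, DMSO, 90 °C) gives benzyl 4,6-bis(benzyloxy)-3-[5-methoxy-2-(methoxycarbonyl)-3-pentanoylphenoxy]-2-pentylbenzoate F2.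
- Hydrogenolysis (H2 1 atm, Pd/C, EtOAc, rt, stopped at full debenzylation to spare the aryl ketone) gives 10.

This costs two more steps.

Step 3. Butyl may add twice to give the 3,3-dibutylphthalide. Alternatively, the tetrahedral alkoxide may close on the neighbouring ester, so that the methyl ester is lost as the lactol.

The fallback replaces the hard nucleophile by a palladium-catalysed acyl coupling. It sets out from 5 and comes back at 7.
- LiOH (2.2 equiv, THF/H2O, rt) saponifies only the unhindered ester, remote from the phenoxide, to give 3-hydroxy-5-methoxy-2-(methoxycarbonyl)benzoic acid F3.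
- EtSH, EDC·HCl and DMAP (CH2Cl2, 0 °C to rt) give methyl 2-[(ethylsulfanyl)carbonyl]-6-hydroxy-4-methoxybenzoate F4.
- Fukuyama coupling with n-BuZnBr (2.5 equiv) and PdCl2(PPh3)2 (5 mol %) in THF/toluene at rt gives 7.

Step 4. Bromine may enter between the two hydroxyls, enter twice, or displace CO2.

The fallback steers the bromination with protecting groups that block the position between the oxygens. It sets out from 8 and comes back at 9.
- NaH and MOMCl (3.5 equiv each, DMF, 0 °C to rt) give methoxymethyl 2,4-bis(methoxymethoxy)-6-pentylbenzoate F5.
- NBS (MeCN, 0 °C) brominates the only accessible ring CH, next to the pentyl group, to give methoxymethyl 3-bromo-4,6-bis(methoxymethoxy)-2-pentylbenzoate F6.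
- 2 M HCl in THF at 40 °C removes the three methoxymethyl groups and gives 9.

**Further compounds**
F1 | step 5 | benzyl 4,6-bis(benzyloxy)-3-bromo-2-pentylbenzoate | CCCCCc1c(Br)c(OCc2ccccc2)cc(OCc2ccccc2)c1C(=O)OCc1ccccc1
F2 | step 5 | benzyl 4,6-bis(benzyloxy)-3-[5-methoxy-2-(methoxycarbonyl)-3-pentanoylphenoxy]-2-pentylbenzoate | CCCCCc1c(Oc2cc(OC)cc(C(=O)CCCC)c2C(=O)OC)c(OCc2ccccc2)cc(OCc2ccccc2)c1C(=O)OCc1ccccc1
F3 | step 3 | 3-hydroxy-5-methoxy-2-(methoxycarbonyl)benzoic acid | COC(=O)c1c(O)cc(OC)cc1C(=O)O
F4 | step 3 | methyl 2-[(ethylsulfanyl)carbonyl]-6-hydroxy-4-methoxybenzoate | CCSC(=O)c1cc(OC)cc(O)c1C(=O)OC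
F5 | step 4 | methoxymethyl 2,4-bis(methoxymethoxy)-6-pentylbenzoate | CCCCCc1cc(OCOC)cc(OCOC)c1C(=O)OCOC
F6 | step 4 | methoxymethyl 3-bromo-4,6-bis(methoxymethoxy)-2-pentylbenzoate | CCCCCc1c(Br)c(OCOC)cc(OCOC)c1C(=O)OCOC
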